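The earlier runs and the new flask come from a simulation on assumed constants; noise was put on by code.

The tempting mistake is to read the yield of E as its selectivity, and so to expect that a flask making less E also makes it less cleanly. Here Z, a complex, turns under held J into E, with two exchanged, and into the other product G.

| flask | Z | J | remark | time |
|---|---|---|---|---|
| Friday's | 8.6 mM | 1.7 mM (held) | run made earlier |  |
| Monday's | 35 mM | 1.7 mM (held) | run made earlier |  |
| eta | 10 mM | 1.7 mM (held) |  | 15 h |
| epsilon | 20 mM | 1.7 mM (held) |  | 15 h |
| beta | 40 mM | 1.7 mM (held) |  | 15 h |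

| run | time / h | E / % | G / % | Z / % |
|---|---|---|---|---|
| Friday's | 1.33 | 1 | 1 | 78 |
| Friday's | 4.00 | 8 | 1 | 56 |
| Friday's | 8.00 | 16 | 6 | 41 |
| Friday's | 10.0 | 20 | 5 | 40 |
| Friday's | 15.0 | 18 | 6 | 35 |
| Monday's | 1.33 | 0 | 0 | 95 |
| Monday's | 4.00 | 0 | 0 | 84 |
| Monday's | 8.00 | 3 | 0 | 72 |
| Monday's | 10.0 | 3 | 0 | 71 |
| Monday's | 15.0 | 7 | 2 | 67 |

(each reading ± 1.5 percentage points)

* share of E in all that became E or G for eta, epsilon, beta, in this order
* the shape of the row from first to last (falls, then rises / rises all the way / rises, then falls / falls all the way / hardly changes)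

- at the start none of J is in solution
- "hardly changes" means that all values lie within two and a half points (for a concentration: within two and a half percent of the largest)

The puzzle is at 15.0 h: Friday's run holds 18% of E and Monday's 7%, much less, yet their shares of E in E plus G read 75.0% and 77.8%.

I clear this up by separating how much enters the pair from how the pair divides. Pooled over Friday's readings from 8.00 h on, G against E comes to 0.315; I carry this as ρ, the amount of G standing per amount of E. Does it drift? Friday's ratio reads 0.375 at 8.00 h and 0.333 at 15.0 h, no real change with a scatter of 1.5 percentage points on so small a G. Monday's test is independent: ρ turns its 7% of E into 2.21% of G, and the reading is 2%. Between Friday's and Monday's charges the size of the pair changes, and within the scatter of the readings its division does not. So I expect a share of 76.1% in eta, epsilon and beta alike.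

The forecast, a little higher than my value, gives 78%, 78% and 78%, shape "hardly changes", noting that “The share shows no clear time or concentration trend”. The flasks give 75.2%, 75.4% and 75.8%: hardly changes.

    Z + D ⇌ X + Q (K = 4.80, k = 0.321 M⁻¹ s⁻¹)
    E ⇌ G (K = 0.334, k = 9.62 × 10⁻⁵ s⁻¹)
    D ⇌ L (K = 2.75, k = 2.81 × 10⁻⁵ s⁻¹)
    Q + D ⇌ X + E (K = 2.50, k = 0.0900 M⁻¹ s⁻¹)
    J ⇌ D, rate k5*(csat - [D]) (kL = 2.95 × 10⁻⁴ s⁻¹)

E and G interconvert, and in eta that pair relaxes with a half-life of 0.501 h, short against the 15 h of the run; for the division of E and G this is thermodynamic rather than kinetic control. So ρ turns eta's 17.0% of E into 5.36% of G, where the flask holds 5.60%, and beta's 4.92% of E into 1.55%, where it holds 1.57%. The falling back of G to E is the main reason for this division: in beta without that step the share of E is 24.1%, against 75.8% with it.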